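**Strategy.** The flavone is cut at C4–C4a and O1–C2, which leads back to ethyl phenylpropiolate and (R)-3,5-dimethoxy-4-(1-methylpiperidin-2-yl)phenol. In ring A, C6 lies para to C8a and between O5 and O7, so this phenol has two interchangeable ortho carbons (future C4a and C8). An intramolecular Friedel–Crafts acylation of the derived (Z)-β-aryloxycinnamic acid, held as its piperidinium chloride, therefore closes pyranone ring C and fixes the 6-substitution in one operation without any regiochemical choice. The piperidine stereocentre is set beforehand by Grignard addition to an N-tert-butanesulfinyl aldimine and is then only carried.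

Key step: step 10

Assumption (chemistry): the Grignard addition of step 4 is taken to follow the closed chair transition state with magnesium on the sulfinyl oxygen. The configuration is to be proved by X-ray analysis at the adduct or the phenol stage. Should the two ortho methoxy groups reverse the facial sense, (R)-tert-butanesulfinamide is used instead of the S reagent and nothing else changes.

Step 1
Reactants: 1 4-hydroxy-2,6-dimethoxybenzaldehyde
Product: 2 2,6-dimethoxy-4-(triisopropylsilyloxy)benzaldehyde
Conditions: TIPSCl (1.2 equiv), imidazole (2 equiv), DMF, 0 °C to rt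
Reagents that add atoms: triisopropylsilyl chloride (TIPSCl), CC(C)[Si](Cl)(C(C)C)C(C)C
Why: Imidazole-promoted silylation of the only phenolic OH (silyl ether formation) should proceed cleanly, and the bulky TIPS ether, which marks the oxygen destined to become O1, tolerates the Grignard reagent, the amide base and the brief cold HCl that follow.

Step 2
Reactants: 2 2,6-dimethoxy-4-(triisopropylsilyloxy)benzaldehyde; 3 (S)-tert-butanesulfinamide
Product: 4 (S)-N-[(E)-[2,6-dimethoxy-4-(triisopropylsilyloxy)phenyl]methylidene]-2-methylpropane-2-sulfinamide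
Conditions: Ti(OEt)4 (2 equiv), THF, 60 °C; brine, filtration through Celite
Reagents that add atoms: none
Why: Ti(OEt)4-mediated condensation of an aldehyde with tert-butanesulfinamide (sulfinimine formation), the titanium reagent acting as Lewis acid and water scavenger, should give only the E aldimine even from this hindered, electron-rich aldehyde, with the sulfur centre untouched.

Step 3
Reactants: 5 1-bromo-4-chlorobutane
Product: 6 4-chlorobutylmagnesium bromide (ether solution, titrated and used at once)
Conditions: Mg turnings (1.2 equiv), 1,2-dibromoethane (cat.), Et2O, 0–20 °C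
Reagents that add atoms: magnesium, [Mg]
Why: Grignard formation by magnesium insertion is much faster at C–Br than at C–Cl and the 4-chlorobutyl reagent is slow to cyclize when kept cool, so the chloride should survive; ether is chosen over THF so that little donor solvent enters step 4.

Step 4
Reactants: 4 (S)-N-[(E)-[2,6-dimethoxy-4-(triisopropylsilyloxy)phenyl]methylidene]-2-methylpropane-2-sulfinamide; 6 4-chlorobutylmagnesium bromide
Product: 7 (S)-N-[(1R)-5-chloro-1-[2,6-dimethoxy-4-(triisopropylsilyloxy)phenyl]pentyl]-2-methylpropane-2-sulfinamide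
Conditions: 6 (2 equiv, Et2O solution) added to 4 in CH2Cl2, −48 °C, then slowly to 0 °C; sat. aq. NH4Cl; chromatography or crystallization to one diastereomer
Reagents that add atoms: none
Why: 1,2-Addition of a Grignard reagent to an N-tert-butanesulfinyl aldimine in a non-coordinating solvent should pass through a six-membered chair transition state with magnesium bound to the sulfinyl oxygen and both tert-butyl and aryl equatorial, which delivers the alkyl group to the face that gives R at carbon from S at sulfur.

Step 5
Reactants: 7 (S)-N-[(1R)-5-chloro-1-[2,6-dimethoxy-4-(triisopropylsilyloxy)phenyl]pentyl]-2-methylpropane-2-sulfinamide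
Product: 8 (2R)-1-[(S)-tert-butylsulfinyl]-2-[2,6-dimethoxy-4-(triisopropylsilyloxy)phenyl]piperidine
Conditions: KN(SiMe3)2 (1.2 equiv), THF, 0 °C to rt
Reagents that add atoms: none
Why: Deprotonation of the sulfinamide N–H and intramolecular SN2 N-alkylation by the primary chloride (6-exo-tet) should close the piperidine without touching the benzylic stereocentre, the aryl silyl ether being stable to the amide base in THF.

Step 6
Reactants: 8 (2R)-1-[(S)-tert-butylsulfinyl]-2-[2,6-dimethoxy-4-(triisopropylsilyloxy)phenyl]piperidine; 9 formaldehyde (37% aqueous)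
Product: 11 (2R)-2-[2,6-dimethoxy-4-(triisopropylsilyloxy)phenyl]-1-methylpiperidine, via secondary amine hydrochloride 10 (not isolated)
Conditions: HCl (4 M in dioxane, 2 equiv), MeOH, 0 °C, 30 min, evaporated cold; then 9 (3 equiv), NaOAc (1.5 equiv), NaBH(OAc)3 (2 equiv), ClCH2CH2Cl, rt; aq. NaHCO3
Reagents that add atoms: none
Why: Acidolysis of the S–N bond in methanol (sulfinyl removal, kept short and cold so that the electron-rich benzylic C–N bond cannot ionize) followed by reductive amination with formaldehyde, in which NaBH(OAc)3 reduces the N-methyleneiminium ion faster than it can isomerize, should give the N-methyl amine with the stereocentre intact, the TIPS ether keeping ring A from reacting with formaldehyde.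

Step 7
Reactants: 11 (2R)-2-[2,6-dimethoxy-4-(triisopropylsilyloxy)phenyl]-1-methylpiperidine
Product: 12 3,5-dimethoxy-4-[(2R)-1-methylpiperidin-2-yl]phenol
Conditions: Bu4NF (1.2 equiv), AcOH (1.2 equiv), THF, 0 °C to rt; aq. NaHCO3, extraction at pH 8–9
Reagents that add atoms: none
Why: Fluoride-induced cleavage of the aryl silyl ether under acetic acid buffering should free the single phenolic oxygen without acid or strong base at the stereocentre, giving the phenol with two equivalent ortho carbons on which configuration and enantiopurity (chiral HPLC) are checked.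

Step 8
Reactants: 12 3,5-dimethoxy-4-[(2R)-1-methylpiperidin-2-yl]phenol; 13 ethyl phenylpropiolate
Product: 14 ethyl (Z)-3-[3,5-dimethoxy-4-[(2R)-1-methylpiperidin-2-yl]phenoxy]-3-phenylprop-2-enoate
Conditions: K2CO3 (0.5 equiv), 13 (1.2 equiv), DMF, 70 °C
Reagents that add atoms: none
Why: Base-catalysed oxa-Michael addition of the phenoxide to the β carbon of the ynoate (the first half of the Ruhemann flavone synthesis) forms O1–C2, anti addition favouring the Z isomer, and any E isomer is tolerable because both converge in step 10.

Step 9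
Reactants: 14 ethyl (Z)-3-[3,5-dimethoxy-4-[(2R)-1-methylpiperidin-2-yl]phenoxy]-3-phenylprop-2-enoate
Product: 15 (Z)-3-[3,5-dimethoxy-4-[(2R)-1-methylpiperidin-2-yl]phenoxy]-3-phenylprop-2-enoic acid hydrochloride
Conditions: LiOH·H2O (3 equiv), THF/H2O, rt; then aq. HCl to pH 1–2, extraction into CHCl3/i-PrOH, toluene azeotrope to dryness
Reagents that add atoms: lithium hydroxide, [Li+].[OH-]; hydrogen chloride, Cl
Why: Saponification of the ethyl ester with LiOH at room temperature (acyl-oxygen ester hydrolysis) should spare the vinylogous carbonate linkage, and acidification with HCl protonates the piperidine nitrogen so that it is masked during the acylation.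

Step 10
Reactants: 15 (Z)-3-[3,5-dimethoxy-4-[(2R)-1-methylpiperidin-2-yl]phenoxy]-3-phenylprop-2-enoic acid hydrochloride
Product: 17 5,7-dimethoxy-6-[(2R)-1-methylpiperidin-2-yl]-2-phenyl-4H-chromen-4-one, via acid chloride hydrochloride 16 (not isolated)
Conditions: (COCl)2 (1.05 equiv), DMF (cat.), CH2Cl2, −20 to 0 °C; then SnCl4 (2 equiv), −20 to 0 °C; cold aq. NaHCO3
Reagents that add atoms: none
Why: Chloroiminium-catalysed conversion of the acid into acid chloride 16 is followed by SnCl4-assisted ionization to a β-aryloxy-stabilised acylium ion whose carbonyl carbon (future C4) attacks one of the two equivalent arene carbons ortho to the vinyl ether oxygen (future C4a), and proton loss restores aromaticity. This is an intramolecular Friedel–Crafts acylation, the acid chloride version of the Ruhemann cyclodehydration of β-aryloxycinnamic acids to flavones, of the same type as chromone formation from aryloxyacrylic and aryloxyfumaric acids. Pyranone ring C is closed in a 6-exo mode at the acyl carbon, the carbonyl oxygen staying outside the ring. No stereocentre is created, and the existing one is protected because the nitrogen stays protonated (no acylammonium ion, hence no von Braun-type C–N cleavage) and the medium is cold and non-ionizing; oxalyl chloride is limited to a slight excess so that it cannot acylate ring A. Site selectivity is not needed, since rotation about the aryl–piperidine bond exchanges the two ortho carbons and both give the 6-isomer, while chemoselectivity over the plain phenyl ring (indenone formation) follows from activation by O1, O5 and O7. Any E acid is funnelled into the same flavone because the push–pull C2=C3 bond of the acid chloride and acylium ion rotates readily.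

Step 11
Reactants: 17 5,7-dimethoxy-6-[(2R)-1-methylpiperidin-2-yl]-2-phenyl-4H-chromen-4-one
Product: 18 5,7-dihydroxy-6-[(2R)-1-methylpiperidin-2-yl]-2-phenyl-4H-chromen-4-one
Conditions: BBr3 (6 equiv), CH2Cl2, −78 °C to rt; aq. NaHCO3 at 0 °C to pH 7–8
Reagents that add atoms: none
Why: Lewis acid ether cleavage with BBr3 (coordination to oxygen, then bromide attack at methyl) should remove both methyl groups at or below room temperature, the 5-ether aided by chelation to C4=O and the 7-ether by its twisted, hindered position, while the absence of hot protic acid avoids Wessely–Moser isomerization to the 8-isomer and ionization of the benzylic C–N bond; enantiopurity is checked again on 17 and 18.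

**Compound list**

1 | 4-hydroxy-2,6-dimethoxybenzaldehyde | COc1cc(O)cc(OC)c1C=O | starting material
2 | 2,6-dimethoxy-4-(triisopropylsilyloxy)benzaldehyde | COc1cc(O[Si](C(C)C)(C(C)C)C(C)C)cc(OC)c1C=O | intermediate
3 | (S)-tert-butanesulfinamide | CC(C)(C)[S@](=O)N | starting material
4 | (S)-N-[(E)-[2,6-dimethoxy-4-(triisopropylsilyloxy)phenyl]methylidene]-2-methylpropane-2-sulfinamide | CC(C)(C)[S@](=O)/N=C/c1c(OC)cc(O[Si](C(C)C)(C(C)C)C(C)C)cc1OC | intermediate
5 | 1-bromo-4-chlorobutane | ClCCCCBr | starting material
6 | 4-chlorobutylmagnesium bromide | ClCCCC[Mg]Br | intermediate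
7 | (S)-N-[(1R)-5-chloro-1-[2,6-dimethoxy-4-(triisopropylsilyloxy)phenyl]pentyl]-2-methylpropane-2-sulfinamide | CC(C)(C)[S@](=O)N[C@H](CCCCCl)c1c(OC)cc(O[Si](C(C)C)(C(C)C)C(C)C)cc1OC | intermediate
8 | (2R)-1-[(S)-tert-butylsulfinyl]-2-[2,6-dimethoxy-4-(triisopropylsilyloxy)phenyl]piperidine | CC(C)(C)[S@](=O)N1CCCC[C@@H]1c1c(OC)cc(O[Si](C(C)C)(C(C)C)C(C)C)cc1OC | intermediate
9 | formaldehyde | C=O | starting material
10 | (2R)-2-[2,6-dimethoxy-4-(triisopropylsilyloxy)phenyl]piperidine hydrochloride (not isolated) | Cl.N1CCCC[C@@H]1c1c(OC)cc(O[Si](C(C)C)(C(C)C)C(C)C)cc1OC | intermediate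
11 | (2R)-2-[2,6-dimethoxy-4-(triisopropylsilyloxy)phenyl]-1-methylpiperidine | CN1CCCC[C@@H]1c1c(OC)cc(O[Si](C(C)C)(C(C)C)C(C)C)cc1OC | intermediate
12 | 3,5-dimethoxy-4-[(2R)-1-methylpiperidin-2-yl]phenol | CN1CCCC[C@@H]1c1c(OC)cc(O)cc1OC | intermediate
13 | ethyl phenylpropiolate | CCOC(=O)C#Cc1ccccc1 | starting material
14 | ethyl (Z)-3-[3,5-dimethoxy-4-[(2R)-1-methylpiperidin-2-yl]phenoxy]-3-phenylprop-2-enoate | CN1CCCC[C@@H]1c1c(OC)cc(O/C(=C\C(=O)OCC)c2ccccc2)cc1OC | intermediate
15 | (Z)-3-[3,5-dimethoxy-4-[(2R)-1-methylpiperidin-2-yl]phenoxy]-3-phenylprop-2-enoic acid hydrochloride | CN1CCCC[C@@H]1c1c(OC)cc(O/C(=C\C(=O)O)c2ccccc2)cc1OC.Cl | intermediate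
16 | (Z)-3-[3,5-dimethoxy-4-[(2R)-1-methylpiperidin-2-yl]phenoxy]-3-phenylprop-2-enoyl chloride hydrochloride (not isolated) | CN1CCCC[C@@H]1c1c(OC)cc(O/C(=C\C(Cl)=O)c2ccccc2)cc1OC.Cl | intermediate
17 | 5,7-dimethoxy-6-[(2R)-1-methylpiperidin-2-yl]-2-phenyl-4H-chromen-4-one | CN1CCCC[C@@H]1c1c(OC)cc2oc(-c3ccccc3)cc(=O)c2c1OC | intermediate
18 | 5,7-dihydroxy-6-[(2R)-1-methylpiperidin-2-yl]-2-phenyl-4H-chromen-4-one | CN1CCCC[C@@H]1c1c(O)cc2oc(-c3ccccc3)cc(=O)c2c1O | target

**Step count.** Total: 11 steps. Longest linear sequence: 10 steps (from 1 through steps 1, 2 and 4–11); the Grignard branch (step 3) joins at step 4.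

**Steps most likely to fail**

Step 10 (ring closure). The activating reagents may attack the very electron-rich ring A intermolecularly (C-acylation by oxalyl chloride, formylation by the chloroiminium species). The acid chloride may oligomerize instead of closing. The Lewis acid may ionize the benzylic C–N bond, so that the piperidine opens and recloses with loss of configuration. The fallback sets out from 12 and returns at 17. It builds ring C in the opposite order by a Baker–Venkataraman-type sequence that still relies on the two equivalent ortho carbons. Acetylation of 12 with Ac2O and BF3·OEt2 (O-acetylation, then Fries shift to either ortho carbon, CH2Cl2, 0 °C to rt) should give 1-[6-hydroxy-2,4-dimethoxy-3-[(2R)-1-methylpiperidin-2-yl]phenyl]ethanone F1. Its dianion (LiN(SiMe3)2, THF, −78 °C) is C-benzoylated with benzoyl chloride to 1-[6-hydroxy-2,4-dimethoxy-3-[(2R)-1-methylpiperidin-2-yl]phenyl]-3-phenylpropane-1,3-dione F2. Cyclodehydration in methanolic HCl at room temperature then gives 17.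

Step 4 (stereocentre). Facial selectivity may be poor or reversed because the ortho methoxy groups compete with the sulfinyl oxygen for magnesium. Addition to the hindered, deactivated aldimine may also be slow, leaving room for β-hydride reduction. The fallback sets out from 6 and returns at 10. It reverses the polarity, so that the imine carries no second donor.
- Electrophile: Bouveault formylation of 6 with DMF gives 5-chloropentanal F3. This is condensed (CuSO4, CH2Cl2) with bought (R)-tert-butanesulfinamide F4 to (R)-N-[(E)-5-chloropentylidene]-2-methylpropane-2-sulfinamide F5.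
- Nucleophile: bought 3,5-dimethoxyphenol F6 is silylated (TIPSCl, imidazole) to (3,5-dimethoxyphenoxy)triisopropylsilane F7. Lithiation between the two methoxy groups (n-BuLi, THF, 0 °C) gives [2,6-dimethoxy-4-(triisopropylsilyloxy)phenyl]lithium F8, which is transmetalated with MgBr2·OEt2 to [2,6-dimethoxy-4-(triisopropylsilyloxy)phenyl]magnesium bromide F9.
- Union and return: addition of F9 to F5 in toluene, through the same chair model, should give (R)-N-[(1R)-5-chloro-1-[2,6-dimethoxy-4-(triisopropylsilyloxy)phenyl]pentyl]-2-methylpropane-2-sulfinamide F10. KN(SiMe3)2 closes (2R)-1-[(R)-tert-butylsulfinyl]-2-[2,6-dimethoxy-4-(triisopropylsilyloxy)phenyl]piperidine F11. Cold HCl in MeOH, as in step 6, delivers 10.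

Step 11 (unmasking). Cleavage of the hindered 7-ether may stall, or long exposure to the Lewis acid may erode configuration or isomerize the ring. The fallback sets out from 17 and returns at 18. It splits the task into a chelation-controlled step and a basic one. BCl3 (CH2Cl2, −78 to 0 °C) removes only the 5-methyl group next to C4=O, giving 5-hydroxy-7-methoxy-6-[(2R)-1-methylpiperidin-2-yl]-2-phenyl-4H-chromen-4-one F12. NaSEt in DMF at 100 °C then cleaves the 7-ether by SN2 attack at methyl, with no acid present, to give 18.

**Further compounds**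

F1 | step 10 | 1-[6-hydroxy-2,4-dimethoxy-3-[(2R)-1-methylpiperidin-2-yl]phenyl]ethanone | CN1CCCC[C@@H]1c1c(OC)cc(O)c(C(C)=O)c1OC
F2 | step 10 | 1-[6-hydroxy-2,4-dimethoxy-3-[(2R)-1-methylpiperidin-2-yl]phenyl]-3-phenylpropane-1,3-dione | CN1CCCC[C@@H]1c1c(OC)cc(O)c(C(=O)CC(=O)c2ccccc2)c1OC
F3 | step 4 | 5-chloropentanal | ClCCCCC=O
F4 | step 4 | (R)-tert-butanesulfinamide (bought) | CC(C)(C)[S@@](=O)N
F5 | step 4 | (R)-N-[(E)-5-chloropentylidene]-2-methylpropane-2-sulfinamide | CC(C)(C)[S@@](=O)/N=C/CCCCCl
F6 | step 4 | 3,5-dimethoxyphenol (bought) | COc1cc(O)cc(OC)c1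
F7 | step 4 | (3,5-dimethoxyphenoxy)triisopropylsilane | COc1cc(OC)cc(O[Si](C(C)C)(C(C)C)C(C)C)c1
F8 | step 4 | [2,6-dimethoxy-4-(triisopropylsilyloxy)phenyl]lithium | COc1cc(O[Si](C(C)C)(C(C)C)C(C)C)cc(OC)c1[Li]
F9 | step 4 | [2,6-dimethoxy-4-(triisopropylsilyloxy)phenyl]magnesium bromide | COc1cc(O[Si](C(C)C)(C(C)C)C(C)C)cc(OC)c1[Mg]Br
F10 | step 4 | (R)-N-[(1R)-5-chloro-1-[2,6-dimethoxy-4-(triisopropylsilyloxy)phenyl]pentyl]-2-methylpropane-2-sulfinamide | CC(C)(C)[S@@](=O)N[C@H](CCCCCl)c1c(OC)cc(O[Si](C(C)C)(C(C)C)C(C)C)cc1OC
F11 | step 4 | (2R)-1-[(R)-tert-butylsulfinyl]-2-[2,6-dimethoxy-4-(triisopropylsilyloxy)phenyl]piperidine | CC(C)(C)[S@@](=O)N1CCCC[C@@H]1c1c(OC)cc(O[Si](C(C)C)(C(C)C)C(C)C)cc1OC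
F12 | step 11 | 5-hydroxy-7-methoxy-6-[(2R)-1-methylpiperidin-2-yl]-2-phenyl-4H-chromen-4-one | CN1CCCC[C@@H]1c1c(OC)cc2oc(-c3ccccc3)cc(=O)c2c1O
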